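## Analysis of the target

The target joins two C6–C3 dimers through a 5,5'-biaryl bond: an olivil-type unit (ring A benzyl group, tetrahydrofuran O1/C2–C5, ring B) and a cycloolivil-type unit (ring C on C1 of a tetralin whose arene is ring D). The tetrahydrofuran carries C2 (S, ring B), C3 (R, CH2OH) and C4 (S, tertiary OH and the 3-hydroxy-4-methoxybenzyl group). The C2 aryl is trans to the C3 CH2OH, and the C4 hydroxyl is trans to the C3 CH2OH, so the benzyl group is cis to it. The tetralin carries C1 (S, ring C), C2 (S, CH2OH) and C3 (S, tertiary OH and CH2OH), with the aryl trans to the C2 CH2OH and the C3 hydroxyl cis to it. The two triads are insulated by the biaryl, so each has to be set in the absolute sense. The weak point is the benzylic C2–O1 ether para to a phenolic oxygen: acid ionizes it (epimerization, or capture by ring A as in the olivil-to-cycloolivil change) and it can be hydrogenolysed. The difficulty is to build two similar but differently cyclized units on a symmetric biphenol and to finish all acid chemistry before the tetrahydrofuran exists. The strategy rests on the C3–C4 bond of the tetrahydrofuran: a methine with a one-carbon arm next to a carbinol carbon with an arylmethyl group is the reduced form of a 3-vinyl-4-arylmethylidene ring, the Alder-ene isomer of a 1,6-enyne.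

## Retrosynthetic reasoning

33 from 32: all six protected hydroxyls of 32 are benzyl ethers, so the last step is a single neutral hydrogenolysis and nothing acidic or basic meets the finished tetrahydrofuran.

32 from 29 (through 30 and 31): the C3 hydroxymethyl is traced to a vinyl group. The C=C bond is cut oxidatively and aldehyde 31 is reduced at once. The vinyl group is the one-carbon arm in the latent form that the ring-forming step leaves behind.

29 from 27 (through 28): the C4–O bond and one benzylic C–H bond are removed. The tertiary carbinol with its benzyl group is the hydride-opening product of spiro-epoxide 28, made from the arylidene of 27. Oxygen delivered anti to the C3 vinyl group ends trans to the future CH2OH, and hydride enters at the benzylic carbon. Adding a benzyl nucleophile to a C4 ketone anti to the C3 substituent would give the wrong C4 epimer. This is done before the vinyl cleavage so that the labile epoxide never meets the oxidant or a neighbouring aldehyde.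

27 from 26: the C3–C4 bond is cut. It is the only ring C–C bond not attached to an arene, and cutting it leaves a propargyl ether of an (E)-propenyl carbinol in which every carbon already has the right oxidation level. The forward reaction is an isomerization that closes the ring, sets C3 and leaves both handles (vinyl, arylidene). It has to control C3 relative to C2, the diene type and the alkene geometry.

26 from 25 and 21: the O1–C5 bond is an etherification. Bromide 21 comes from 17 and 19 through 18 and 20 (aryl–alkyne bond, then activation).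

25 from 16 and 22: the C2–propenyl bond is made by a catalyst-controlled alkenylzinc addition (through 23 and 24). This sets C2, from which C3 and C4 are relayed; the tetralin centres are too remote to help.

16 from 12 (through 13, 14 and 15): only functional-group changes. The imide and the dioxolanone of 13 are reduced to the triol 14, the two primary hydroxyls are benzylated, and the second formyl group is masked as an acetal while hydride and base are used.

12 from 11: the C1–C8a bond is cut. Ring D is nucleophilic para to its OMe group and C1 is a stabilized benzylic cation, so an acid-mediated ring closure gives the 1,2-trans tetralin. It is placed here because ring B then carries only a deactivating formyl group.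

11 from 9 and 2: the C1–C2 bond is an auxiliary-controlled aldol addition (through 10) that sets tetralin C2. Dialdehyde 2 (from 1) is symmetric, so one formyl group reacts when 2 is in excess.

9 from 7, and 7 from 4 and 6: the bond between tetralin C3 and C4 is an alkylation of dioxolanone 4 (from 3) with bromide 6 (from 5). It installs the quaternary carbinol from the chiral pool with retention; 8 is the activated acid.

## Alternatives that were turned down

Alternative 1: The tetralin C1–C8a bond is traced to a second olivil-type ring, so that ring A pivalate A1 would arise from bis-tetrahydrofuran A2. In the forward step acid ionizes the benzylic C–O bond of the unit whose benzyl arene is free 4-hydroxy-3-methoxyphenyl, that arene closes the six-membered ring para to its OMe group, and the C3 CH2OH is released. In its favour: both halves come from the same chemistry run in two directions on one symmetric dialdehyde (2 would serve), the rearrangement carries two centres over unchanged and sets C1 trans, and no separate tetralin synthesis is needed. On step economy it is stronger than the route chosen here. Against it: both benzylic ethers of A2 sit on the same kind of para-oxygenated ring and ionize alike, so selectivity rests only on the nucleophilicity gap between a free guaiacyl ring and an acylated ring A. Ring A still has an open position ortho to its CH2 group. Reversible ionization can epimerize C2 of the unit that must stay. The step comes last on an unprotected polyol, with no way to correct it. The chosen strategy pays with more steps but uses acid only before any tetrahydrofuran exists and closes that ring under neutral palladium catalysis.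

Alternative 2: The tetralin C1–C2 and C3–C4 bonds are cut as a [4+2] addition, giving tetralin ester A3 from aldehyde A4 and allenoate A5. In the forward step 365 nm light converts A4 into its (E)-dienol, which adds the ester-bearing double bond of A5 and leaves an exocyclic methylene at C3. In its favour: one step builds ring D with its oxygen pattern, the C2 carboxyl, a C3 handle for the carbinol and a C1 hydroxyl for later arylation. For the tetralin alone it is shorter than steps 2 to 7 here. Against it: it solves only the cycloolivil half and leaves the acid-labile tetrahydrofuran without a plan. The C1 aryl would have to be added afterwards by ionization and mono-arylation of a symmetric biphenol. The absolute sense needs a chiral promoter for a photoenol–allene addition. The later dihydroxylation at C3 must occur cis to the C2 substituent without an obvious control element. The chosen strategy addresses the harder ring directly and assigns every tetralin centre to a chiral-pool or auxiliary-controlled step.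

Alternative 3: The O1–C2 bond is cut, giving tetrahydrofuran A6 from acyclic triol A7. In the forward step a mild silver oxidant converts the para-hydroxybenzyl CH2 of ring B into quinone methide A8, and the primary hydroxyl on the carbon attached to the tertiary carbinol adds to it. In its favour: the closure forms only a C–O bond, needs no transition-metal catalysis, and C3 and C4 are already fixed in the open chain, so there is no epoxidation-face question. On that point it is stronger than the chosen route. Against it: C2 is set by conjugate addition to a planar quinone methide under weak control. The free ortho-aryl phenols are themselves oxidizable. A6 still carries a formyl group on ring C, so the tetralin would have to be built by acid after the acid-labile ring exists. The chosen strategy sets C2 by a catalyst before ring closure, relays it to C3 and C4, and keeps acid ahead of the tetrahydrofuran.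

Key step: step 16

Locants used below: tetrahydrofuran O1, C2 (aryl), C3, C4 (carbinol), C5; tetralin C1 (aryl) to C4; ring B sits on the tetrahydrofuran, ring C on the tetralin. "Protected cycloolivil unit" means the (1S,2S,3S)-7-(benzyloxy)-2,3-bis(benzyloxymethyl)-3-hydroxy-6-methoxy-1,2,3,4-tetrahydronaphthalen-1-yl group.

Assumption: (−)-3-exo-morpholinoisoborneol is taken to deliver alkenyl groups to the Si face of aromatic aldehydes as it does alkyl groups; if the sense were opposite, the (+)-ligand would be used.

## Route

Step 1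
Reactants: 1 dehydrodivanillin
Product: 2 6,6'-bis(benzyloxy)-5,5'-dimethoxybiphenyl-3,3'-dicarbaldehyde
Conditions: BnBr, K2CO3, DMF, 60 °C
Reagents that add atoms: benzyl bromide, BrCc1ccccc1
Why: Williamson etherification of both phenols; the benzyl ethers mask them against the bases, oxidants and organometallic reagents that follow.

Step 2
Reactants: 3 (S)-malic acid
Product: 4 2-[(2S,4S)-2-tert-butyl-5-oxo-1,3-dioxolan-4-yl]acetic acid (cis)
Conditions: t-BuCHO, TsOH (cat.), H2SO4 (cat.), pentane, reflux, water separator; recrystallization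
Reagents that add atoms: pivalaldehyde, CC(C)(C)C=O
Why: Acid-catalysed acetalization of the α-hydroxy acid unit; the cis isomer should be the major, crystalline product, so the acetal carbon is set by the malic acid centre and stores its configuration.

Step 3
Reactants: 5 [4-(benzyloxy)-3-methoxyphenyl]methanol
Product: 6 1-(benzyloxy)-4-(bromomethyl)-2-methoxybenzene
Conditions: PBr3, Et2O, 0 °C
Reagents that add atoms: phosphorus tribromide, BrP(Br)Br
Why: Bromination of an activated benzylic alcohol; the electron-rich bromide is used at once.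

Step 4
Reactants: 4 dioxolanone acid; 6 benzylic bromide
Product: 7 2-[(2S,4S)-4-(4-benzyloxy-3-methoxybenzyl)-2-tert-butyl-5-oxo-1,3-dioxolan-4-yl]acetic acid
Conditions: LiN(SiMe3)2 (2.1 equiv), THF, −78 °C; then 6, −78 → −20 °C; 1 M HCl work-up
Reagents that add atoms: none
Why: Enolate alkylation with self-regeneration of the stereocentre: the electrophile enters anti to the tert-butyl group, so the benzyl group replaces hydrogen with retention and gives the quaternary carbinol carbon that becomes tetralin C3. The dioxolanone keeps the tertiary hydroxyl and its carboxyl protected.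

Step 5
Reactants: 7 alkylated dioxolanone acid
Product: 9 (4S)-4-benzyl-3-{2-[(2S,4S)-4-(4-benzyloxy-3-methoxybenzyl)-2-tert-butyl-5-oxo-1,3-dioxolan-4-yl]acetyl}oxazolidin-2-one, via mixed pivalic anhydride 8 (not isolated)
Conditions: PivCl, Et3N, THF, −20 °C; then (S)-4-benzyloxazolidin-2-one, LiCl, −20 °C → rt
Reagents that add atoms: pivaloyl chloride, CC(C)(C)C(=O)Cl (in 8 only); (S)-4-benzyloxazolidin-2-one, O=C1N[C@@H](Cc2ccccc2)CO1
Why: N-acylation of the oxazolidinone through the mixed anhydride; attack should take the less hindered acyl carbonyl of 8 and leave the dioxolanone alone.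

Step 6
Reactants: 9 imide; 2 dialdehyde (about 2.5 equiv)
Product: 11 syn-aldol adduct (4S)-4-benzyl-3-{(2R,3S)-3-[6,6'-bis(benzyloxy)-3'-formyl-5,5'-dimethoxybiphenyl-3-yl]-2-[(2S,4S)-4-(4-benzyloxy-3-methoxybenzyl)-2-tert-butyl-5-oxo-1,3-dioxolan-4-yl]-3-hydroxypropanoyl}oxazolidin-2-one, via boron enolate 10 (not isolated)
Conditions: Bu2BOTf, i-Pr2NEt, CH2Cl2, −78 → 0 °C; then 2, −78 → 0 °C; pH 7 buffer, MeOH, H2O2, 0 °C (brief)
Reagents that add atoms: dibutylboryl triflate, CCCCB(CCCC)OS(=O)(=O)C(F)(F)F (in 10 only)
Why: Evans syn-aldol reaction: the (Z)-boron enolate adds through a closed chair transition state, and the (S)-benzyl auxiliary fixes the enolate carbon (tetralin C2); the carbinol configuration is lost later. Dialdehyde 2 is symmetric and used in excess, so mono-addition needs no prior differentiation and the surplus is recovered.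

Step 7
Reactants: 11 aldol adduct
Product: 12 tetralin (1S,2R,3S): C1 bears the 6,6'-bis(benzyloxy)-3'-formyl-5,5'-dimethoxybiphenyl-3-yl group trans to the C2 carbonyl of the N-acyl (4S)-4-benzyloxazolidin-2-one; C3 is the spiro carbon of the (2S)-2-tert-butyl-1,3-dioxolan-4-one with its ring oxygen cis to the C2 acyl group; 7-OBn and 6-OMe on ring D
Conditions: CF3CO2H (10 equiv), CH2Cl2, 0 °C
Reagents that add atoms: none
Why: Intramolecular Friedel–Crafts alkylation: acid ionizes the benzylic carbinol para to the benzyloxy group of ring C, and ring D closes the six-membered ring para to its OMe group. The aryl group should take the equatorial position trans to the C2 acyl group. The formyl group deactivates ring B, which stays untouched.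

Step 8
Reactants: 12 tetralin aldehyde
Product: 13 dimethyl acetal of 12
Conditions: HC(OMe)3, MeOH, camphorsulfonic acid (cat.), rt
Reagents that add atoms: trimethyl orthoformate, COC(OC)OC
Why: Acid-catalysed acetalization protects the remaining aldehyde against the hydride and base of the next two steps, under conditions too mild to open the imide or the dioxolanone.

Step 9
Reactants: 13 acetal
Product: 14 (1S,2S,3S)-triol: 3'-[7-(benzyloxy)-3-hydroxy-2,3-bis(hydroxymethyl)-6-methoxytetralin-1-yl]-6,6'-bis(benzyloxy)-5,5'-dimethoxybiphenyl-3-carbaldehyde dimethyl acetal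
Conditions: LiAlH4, THF, 0 °C → rt; H2O, aq NaOH
Reagents that add atoms: none
Why: Hydride reduction cleaves the imide to the C2 CH2OH and opens the dioxolanone to the tertiary alcohol and the C3 CH2OH in one operation. No stereocentre is touched.

Step 10
Reactants: 14 triol
Product: 16 3'-(protected cycloolivil unit)-6,6'-bis(benzyloxy)-5,5'-dimethoxybiphenyl-3-carbaldehyde, via dimethyl acetal 15 (not isolated)
Conditions: NaH (2.3 equiv), BnBr (2.3 equiv), Bu4NI (cat.), THF/DMF, 0 °C → rt; then 1 M HCl, THF, rt
Reagents that add atoms: benzyl bromide, BrCc1ccccc1; water, O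
Why: Williamson benzylation of the two primary hydroxyls; the hindered tertiary hydroxyl is left, and its benzylation would be harmless because all benzyl ethers fall together at the end. The acidic work-up hydrolyses the acetal of 15.

Step 11
Reactants: 17 5-bromo-2-methoxyphenol
Product: 18 2-(benzyloxy)-4-bromo-1-methoxybenzene
Conditions: BnBr, K2CO3, DMF, rt
Reagents that add atoms: benzyl bromide, BrCc1ccccc1
Why: Williamson etherification of the phenol.

Step 12
Reactants: 18 aryl bromide; 19 propargyl alcohol
Product: 20 3-[3-(benzyloxy)-4-methoxyphenyl]prop-2-yn-1-ol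
Conditions: Pd(PPh3)2Cl2 (cat.), CuI (cat.), Et3N, 70 °C
Reagents that add atoms: none
Why: Sonogashira coupling of the aryl bromide with the terminal alkyne; the free hydroxyl is tolerated.

Step 13
Reactants: 20 propargylic alcohol
Product: 21 2-(benzyloxy)-4-(3-bromoprop-1-ynyl)-1-methoxybenzene
Conditions: CBr4, PPh3, CH2Cl2, 0 °C
Reagents that add atoms: carbon tetrabromide, BrC(Br)(Br)Br
Why: Appel bromination of the primary propargylic alcohol under neutral conditions.

Step 14
Reactants: 16 aldehyde; 22 (E)-1-bromoprop-1-ene
Product: 25 (1S,2E)-1-[3'-(protected cycloolivil unit)-6,6'-bis(benzyloxy)-5,5'-dimethoxybiphenyl-3-yl]but-2-en-1-ol, via (E)-prop-1-enyllithium 23 (not isolated), via bis[(E)-prop-1-enyl]zinc 24 (not isolated)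
Conditions: 22, t-BuLi (2 equiv per 22), Et2O, −78 °C; ZnBr2 (0.5 equiv per 23), −78 → 0 °C; N,N,N',N'-tetraethylethylenediamine, (−)-3-exo-morpholinoisoborneol (10 mol%), toluene; then 16, −10 → 0 °C; aq NH4Cl
Reagents that add atoms: tert-butyllithium, CC(C)(C)[Li] (lithium in 23 only); zinc bromide, [Zn+2].[Br-].[Br-] (zinc in 24 only)
Why: Amino-alcohol-catalysed enantioselective addition of an alkenylzinc reagent to an aromatic aldehyde. Bromine–lithium exchange at −78 °C and transmetalation keep the (E) geometry, the diamine binds LiBr so that the uncatalysed addition is suppressed, and the chiral zinc aminoalkoxide should deliver the propenyl group to the Si face to set C2 as S. The tertiary hydroxyl is carried as its zinc alkoxide, for which excess reagent is used.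

Step 15
Reactants: 25 allylic alcohol; 21 propargylic bromide
Product: 26 enyne ether: the 3-[3-(benzyloxy)-4-methoxyphenyl]prop-2-ynyl ether of 25 (carbinol carbon S)
Conditions: NaH (1.2 equiv), THF/DMF (4:1), 0 °C; then 21 (1.2 equiv), 0 °C → rt
Reagents that add atoms: none
Why: Williamson etherification of the secondary benzylic allylic alkoxide with a reactive propargylic bromide; with little excess of base the hindered tertiary hydroxyl should not be alkylated.

Step 16
Reactants: 26 enyne ether
Product: 27 (2S,3S)-2-[3'-(protected cycloolivil unit)-6,6'-bis(benzyloxy)-5,5'-dimethoxybiphenyl-3-yl]-4-[(Z)-3-(benzyloxy)-4-methoxybenzylidene]-3-vinyltetrahydrofuran (aryl and vinyl trans)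
Conditions: Pd(OAc)2 (5 mol%), N,N'-bis(benzylidene)ethylenediamine (5 mol%), AcOH (10 mol%), benzene, 60 °C, stopped at full conversion
Reagents that add atoms: none
Why: This is a known reaction type, the palladium-catalysed Alder-ene cycloisomerization of 1,6-enynes to 1,4-dienes, applied to a propargyl ether of an (E)-propenyl carbinol with an aryl-capped alkyne. A hydridopalladium acetate formed from divalent palladium and AcOH adds syn across the alkyne with palladium on the carbon next to the OCH2 group; the other regioisomer cannot reach the alkene and reverts. The alkenylpalladium inserts the propenyl double bond in a 5-exo-trig closure that forms C3–C4 and the tetrahydrofuran, and β-hydride elimination from the methyl group releases the C3 vinyl group and the catalyst. Syn hydropalladation followed by insertion with retention fixes the arylidene as Z, the aryl group on the C5 side. C3 is set by the C2 centre: in the chair-like insertion transition state the C2 aryl sits pseudo-equatorial, which puts the new C3 substituent trans to it. The step needs the 1,4-diene and not the 1,3-diene; the freely rotating methyl group offers three syn β-hydrogens, whereas the ring C3–H would have to eclipse the new ring bond. It also needs the doubly activated C2–O bond to survive, which the absence of zerovalent palladium and of strong acid should allow.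

Step 17
Reactants: 27 diene
Product: 29 (2S,3R,4S)-2-[3'-(protected cycloolivil unit)-6,6'-bis(benzyloxy)-5,5'-dimethoxybiphenyl-3-yl]-4-[3-(benzyloxy)-4-methoxybenzyl]-3-vinyltetrahydrofuran-4-ol (hydroxyl trans to vinyl), via spiro-epoxide 28 (not isolated)
Conditions: dimethyldioxirane (1.1 equiv), acetone/CH2Cl2, −20 °C; evaporation; LiAlH4, THF, 0 °C
Reagents that add atoms: dimethyldioxirane, CC1(C)OO1
Why: A neutral dioxirane takes the electron-rich trisubstituted arylidene in preference to the monosubstituted vinyl group and should attack the face anti to the adjacent C3 vinyl group, which puts oxygen on C4 trans to it. The acid-labile p-methoxyphenyl epoxide 28 is not purified. LiAlH4 opens it by hydride attack at the less substituted benzylic carbon, giving the C4 tertiary alcohol with the ring A benzyl group.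

Step 18
Reactants: 29 vinyl carbinol
Product: 32 hexabenzyl ether of the target: (2S,3R,4S)-2-[3'-(protected cycloolivil unit)-6,6'-bis(benzyloxy)-5,5'-dimethoxybiphenyl-3-yl]-4-[3-(benzyloxy)-4-methoxybenzyl]-3-(hydroxymethyl)tetrahydrofuran-4-ol, via vicinal diol 30 (not isolated), via aldehyde 31 (not isolated)
Conditions: OsO4 (2 mol%), NaIO4 (4 equiv), 2,6-lutidine, dioxane/H2O (3:1), rt; extractive work-up; NaBH4, MeOH, 0 °C
Reagents that add atoms: osmium tetroxide, O=[Os](=O)(=O)=O, re-formed by sodium periodate, [Na+].[O-]I(=O)(=O)=O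
Why: Lemieux–Johnson cleavage: dihydroxylation of the only remaining alkene and periodate cleavage of diol 30 give aldehyde 31, which is reduced at once to avoid epimerization at C3 or β-elimination. The lutidine buffer keeps the medium near neutral.

Step 19
Reactants: 32 hexabenzyl ether
Product: 33 target CNP0252244.1
Conditions: H2 (1 atm), Pd/C (10%), EtOAc/MeOH (1:1), rt
Reagents that add atoms: none
Why: Hydrogenolysis of the four aryl and two alkyl benzyl ethers under neutral conditions. The benzylic C2–O1 bond of the tetrahydrofuran should be cleaved much more slowly without acid, and the reaction is stopped when the last benzyl ether is gone.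

## Compound list

1 | dehydrodivanillin | COc1cc(C=O)cc(-c2cc(C=O)cc(OC)c2O)c1O | starting material
2 | 6,6'-bis(benzyloxy)-5,5'-dimethoxybiphenyl-3,3'-dicarbaldehyde | COc1cc(C=O)cc(-c2cc(C=O)cc(OC)c2OCc2ccccc2)c1OCc1ccccc1 | intermediate
3 | (S)-malic acid | O[C@@H](CC(=O)O)C(=O)O | starting material
4 | 2-[(2S,4S)-2-tert-butyl-5-oxo-1,3-dioxolan-4-yl]acetic acid | O=C1O[C@@H](C(C)(C)C)O[C@H]1CC(=O)O | intermediate
5 | [4-(benzyloxy)-3-methoxyphenyl]methanol | OCc1ccc(OCc2ccccc2)c(OC)c1 | starting material
6 | 1-(benzyloxy)-4-(bromomethyl)-2-methoxybenzene | BrCc1ccc(OCc2ccccc2)c(OC)c1 | intermediate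
7 | 2-[(2S,4S)-4-(4-benzyloxy-3-methoxybenzyl)-2-tert-butyl-5-oxo-1,3-dioxolan-4-yl]acetic acid | O=C1O[C@@H](C(C)(C)C)O[C@@]1(Cc1ccc(OCc2ccccc2)c(OC)c1)CC(=O)O | intermediate
8 | mixed pivalic anhydride of 7 | O=C1O[C@@H](C(C)(C)C)O[C@@]1(Cc1ccc(OCc2ccccc2)c(OC)c1)CC(=O)OC(=O)C(C)(C)C | intermediate (not isolated)
9 | N-acyl oxazolidinone of 7 with (S)-4-benzyloxazolidin-2-one | O=C1O[C@@H](C(C)(C)C)O[C@@]1(Cc1ccc(OCc2ccccc2)c(OC)c1)CC(=O)N1[C@@H](Cc2ccccc2)COC1=O | intermediate
10 | (Z)-dibutylboron enolate of 9 | CCCCB(CCCC)O/C(=C\[C@]1(Cc2ccc(OCc3ccccc3)c(OC)c2)O[C@H](C(C)(C)C)OC1=O)N1[C@@H](Cc2ccccc2)COC1=O | intermediate (not isolated)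
11 | syn-aldol adduct of 9 with one formyl group of 2 (α-carbon R, carbinol S) | O=Cc1cc(OC)c(OCc2ccccc2)c(-c2cc([C@@H](O)[C@@H](C(=O)N3[C@@H](Cc4ccccc4)COC3=O)[C@]3(Cc4ccc(OCc5ccccc5)c(OC)c4)O[C@H](C(C)(C)C)OC3=O)cc(OC)c2OCc2ccccc2)c1 | intermediate
12 | (1S,2R,3S)-tetralin with C2 imide and C3 spiro-dioxolanone, ring B formyl | O=Cc1cc(OC)c(OCc2ccccc2)c(-c2cc([C@H]3c4cc(OCc5ccccc5)c(OC)cc4C[C@]4(O[C@H](C(C)(C)C)OC4=O)[C@@H]3C(=O)N3[C@@H](Cc4ccccc4)COC3=O)cc(OC)c2OCc2ccccc2)c1 | intermediate
13 | dimethyl acetal of 12 | COC(OC)c1cc(OC)c(OCc2ccccc2)c(-c2cc([C@H]3c4cc(OCc5ccccc5)c(OC)cc4C[C@]4(O[C@H](C(C)(C)C)OC4=O)[C@@H]3C(=O)N3[C@@H](Cc4ccccc4)COC3=O)cc(OC)c2OCc2ccccc2)c1 | intermediate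
14 | (1S,2S,3S)-tetralin triol, ring B dimethyl acetal | COC(OC)c1cc(OC)c(OCc2ccccc2)c(-c2cc([C@H]3c4cc(OCc5ccccc5)c(OC)cc4C[C@@](O)(CO)[C@@H]3CO)cc(OC)c2OCc2ccccc2)c1 | intermediate
15 | bis(benzyloxymethyl) tetralin, ring B dimethyl acetal | COC(OC)c1cc(OC)c(OCc2ccccc2)c(-c2cc([C@H]3c4cc(OCc5ccccc5)c(OC)cc4C[C@@](O)(COCc4ccccc4)[C@@H]3COCc3ccccc3)cc(OC)c2OCc2ccccc2)c1 | intermediate (not isolated)
16 | 3'-(protected cycloolivil unit)-6,6'-bis(benzyloxy)-5,5'-dimethoxybiphenyl-3-carbaldehyde | O=Cc1cc(OC)c(OCc2ccccc2)c(-c2cc([C@H]3c4cc(OCc5ccccc5)c(OC)cc4C[C@@](O)(COCc4ccccc4)[C@@H]3COCc3ccccc3)cc(OC)c2OCc2ccccc2)c1 | intermediate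
17 | 5-bromo-2-methoxyphenol | COc1ccc(Br)cc1O | starting material
18 | 2-(benzyloxy)-4-bromo-1-methoxybenzene | COc1ccc(Br)cc1OCc1ccccc1 | intermediate
19 | propargyl alcohol | C#CCO | starting material
20 | 3-[3-(benzyloxy)-4-methoxyphenyl]prop-2-yn-1-ol | COc1ccc(C#CCO)cc1OCc1ccccc1 | intermediate
21 | 2-(benzyloxy)-4-(3-bromoprop-1-ynyl)-1-methoxybenzene | COc1ccc(C#CCBr)cc1OCc1ccccc1 | intermediate
22 | (E)-1-bromoprop-1-ene | C/C=C/Br | starting material
23 | (E)-prop-1-enyllithium | C/C=C/[Li] | intermediate (not isolated)
24 | bis[(E)-prop-1-enyl]zinc | C/C=C/[Zn]/C=C/C | intermediate (not isolated)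
25 | (1S,2E)-1-aryl-but-2-en-1-ol (aryl = ring B of the biaryl carrying the protected cycloolivil unit) | C/C=C/[C@@H](c1cc(OC)c(OCc2ccccc2)c(-c2cc([C@H]3c4cc(OCc5ccccc5)c(OC)cc4C[C@@](O)(COCc4ccccc4)[C@@H]3COCc3ccccc3)cc(OC)c2OCc2ccccc2)c1)O | intermediate
26 | 3-arylprop-2-ynyl ether of 25 (1,6-enyne) | C/C=C/[C@@H](c1cc(OC)c(OCc2ccccc2)c(-c2cc([C@H]3c4cc(OCc5ccccc5)c(OC)cc4C[C@@](O)(COCc4ccccc4)[C@@H]3COCc3ccccc3)cc(OC)c2OCc2ccccc2)c1)OCC#Cc1ccc(OC)c(OCc2ccccc2)c1 | intermediate
27 | (2S,3S)-trans-2-aryl-3-vinyl-4-[(Z)-arylmethylidene]tetrahydrofuran | COc1ccc(/C=C2\CO[C@H](c3cc(OC)c(OCc4ccccc4)c(-c4cc([C@H]5c6cc(OCc7ccccc7)c(OC)cc6C[C@@](O)(COCc6ccccc6)[C@@H]5COCc5ccccc5)cc(OC)c4OCc4ccccc4)c3)[C@H]2C=C)cc1OCc1ccccc1 | intermediate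
28 | spiro-epoxide of 27, oxygen on C4 anti to the vinyl group (C4 S, benzylic carbon R) | COc1ccc([C@H]2O[C@@]23CO[C@H](c4cc(OC)c(OCc5ccccc5)c(-c5cc([C@H]6c7cc(OCc8ccccc8)c(OC)cc7C[C@@](O)(COCc7ccccc7)[C@@H]6COCc6ccccc6)cc(OC)c5OCc5ccccc5)c4)[C@H]3C=C)cc1OCc1ccccc1 | intermediate (not isolated)
29 | (2S,3R,4S)-2-aryl-4-[3-(benzyloxy)-4-methoxybenzyl]-3-vinyltetrahydrofuran-4-ol | COc1ccc(C[C@@]2(O)CO[C@H](c3cc(OC)c(OCc4ccccc4)c(-c4cc([C@H]5c6cc(OCc7ccccc7)c(OC)cc6C[C@@](O)(COCc6ccccc6)[C@@H]5COCc5ccccc5)cc(OC)c4OCc4ccccc4)c3)[C@H]2C=C)cc1OCc1ccccc1 | intermediate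
30 | 1,2-diol from the vinyl group of 29 (both epimers at the new carbinol) | COc1ccc(C[C@@]2(O)CO[C@H](c3cc(OC)c(OCc4ccccc4)c(-c4cc([C@H]5c6cc(OCc7ccccc7)c(OC)cc6C[C@@](O)(COCc6ccccc6)[C@@H]5COCc5ccccc5)cc(OC)c4OCc4ccccc4)c3)[C@H]2C(O)CO)cc1OCc1ccccc1 | intermediate (not isolated)
31 | C3 aldehyde | COc1ccc(C[C@@]2(O)CO[C@H](c3cc(OC)c(OCc4ccccc4)c(-c4cc([C@H]5c6cc(OCc7ccccc7)c(OC)cc6C[C@@](O)(COCc6ccccc6)[C@@H]5COCc5ccccc5)cc(OC)c4OCc4ccccc4)c3)[C@H]2C=O)cc1OCc1ccccc1 | intermediate (not isolated)
32 | hexabenzyl ether of the target | COc1ccc(C[C@@]2(O)CO[C@H](c3cc(OC)c(OCc4ccccc4)c(-c4cc([C@H]5c6cc(OCc7ccccc7)c(OC)cc6C[C@@](O)(COCc6ccccc6)[C@@H]5COCc5ccccc5)cc(OC)c4OCc4ccccc4)c3)[C@H]2CO)cc1OCc1ccccc1 | intermediate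
33 | CNP0252244.1 | COc1ccc(C[C@@]2(O)CO[C@H](c3cc(OC)c(O)c(-c4cc([C@H]5c6cc(O)c(OC)cc6C[C@@](O)(CO)[C@@H]5CO)cc(OC)c4O)c3)[C@H]2CO)cc1O | target

## Step count and least certain steps

Total: 19 steps. Longest linear sequence: 14 steps (3 → 4 → 7 → 9 → 11 → 12 → 13 → 14 → 16 → 25 → 26 → 27 → 29 → 32 → 33).

Step 16 (key step). The likeliest failures are β-hydride elimination toward the ring C3–H or later palladium-hydride migration of the skipped diene into conjugation, and only moderate trans control at C3, because the (E)-alkene exerts little allylic strain and the C2 aryl is the sole control element. Ionization of the benzylic allylic ether is a lesser risk. The fallback makes the same C3–C4 bond by a Heck cyclization and adds ring A afterwards. It sets out from 25, which is alkylated with 2,3-dibromopropene (NaH) to the 2-bromoprop-2-enyl ether F1. A 5-exo Heck closure (Pd(OAc)2, PPh3, Et3N, MeCN, 80 °C) then gives the 4-methylidene-3-vinyltetrahydrofuran F2. Dimethyldioxirane epoxidizes the 1,1-disubstituted alkene anti to the vinyl group to spiro-epoxide F3. The aryl Grignard reagent F4, made from bromide 18 with Mg, opens F3 at its CH2 terminus under CuI catalysis. The route is rejoined at 29.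

Step 17. The dioxirane may attack the face syn to the vinyl group if the C2 aryl, which lies on the face to be attacked, outweighs the adjacent vinyl group. The p-methoxyphenyl epoxide may also rearrange under trace acid before it is reduced. The fallback replaces substrate control by catalyst control: a Shi epoxidation (fructose-derived chiral ketone, KHSO5, pH 10.5 buffer) with the ketone enantiomer chosen to reinforce attack anti to the vinyl group; the basic buffer also protects the epoxide. It sets out from 27 and rejoins at 28. No new compound arises (F0).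

Step 14. Enantioselectivity may erode through the LiBr-promoted background addition, through the zinc alkoxide of the tertiary hydroxyl, or through partial E/Z isomerization of the alkenyllithium if the temperature rises. The fallback sets out from 16 and adds propyne enantioselectively (Et2Zn, Ti(OiPr)4, 1,1'-bi-2-naphthol of the enantiomer that attacks the Si face) to give the propargylic alcohol F5. Hydroxyl-directed trans-reduction with NaAlH2(OCH2CH2OMe)2 then gives the (E)-allylic alcohol, and the route is rejoined at 25.

Step 15. The tertiary alkoxide may compete for the bromide, and the aryl-substituted propargylic bromide may undergo base-induced SN2' substitution or propargyl–allenyl isomerization. The fallback sets out from 25 and etherifies it with propargyl bromide itself (NaH, 1.1 equiv) to the terminal alkyne ether F6. Sonogashira coupling of F6 with aryl bromide 18 (Pd(PPh3)2Cl2, CuI, Et3N) then gives the enyne, and the route is rejoined at 26.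

Step 9. Hydride may attack the ring carbonyl of the oxazolidinone (endocyclic cleavage), because the acyl carbonyl is flanked by a methine and a quaternary carbon; the hindered dioxolanone may also be reduced incompletely. The fallback sets out from 13 and removes the auxiliary hydrolytically with LiOH/H2O2, which attacks the exocyclic carbonyl and also opens the dioxolanone, giving the hydroxy diacid F7 after a pH 4 work-up. LiAlH4 reduces F7 to the triol, and the route is rejoined at 14.

## Further compounds

F1 | step 16 | 2-bromoprop-2-enyl ether of 25 | C/C=C/[C@@H](c1cc(OC)c(OCc2ccccc2)c(-c2cc([C@H]3c4cc(OCc5ccccc5)c(OC)cc4C[C@@](O)(COCc4ccccc4)[C@@H]3COCc3ccccc3)cc(OC)c2OCc2ccccc2)c1)OCC(Br)=C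
F2 | step 16 | (2S,3S)-2-aryl-4-methylidene-3-vinyltetrahydrofuran (aryl and vinyl trans) | C=C1CO[C@H](c2cc(OC)c(OCc3ccccc3)c(-c3cc([C@H]4c5cc(OCc6ccccc6)c(OC)cc5C[C@@](O)(COCc5ccccc5)[C@@H]4COCc4ccccc4)cc(OC)c3OCc3ccccc3)c2)[C@H]1C=C
F3 | step 16 | spiro-epoxide of F2, oxygen on C4 anti to the vinyl group | C1O[C@@]12CO[C@H](c3cc(OC)c(OCc4ccccc4)c(-c4cc([C@H]5c6cc(OCc7ccccc7)c(OC)cc6C[C@@](O)(COCc6ccccc6)[C@@H]5COCc5ccccc5)cc(OC)c4OCc4ccccc4)c3)[C@H]2C=C
F4 | step 16 | [3-(benzyloxy)-4-methoxyphenyl]magnesium bromide | COc1ccc([Mg]Br)cc1OCc1ccccc1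
F0 | step 17 | none | none
F5 | step 14 | (1R)-1-aryl-but-2-yn-1-ol (same spatial arrangement as 25) | CC#C[C@@H](c1cc(OC)c(OCc2ccccc2)c(-c2cc([C@H]3c4cc(OCc5ccccc5)c(OC)cc4C[C@@](O)(COCc4ccccc4)[C@@H]3COCc3ccccc3)cc(OC)c2OCc2ccccc2)c1)O
F6 | step 15 | prop-2-ynyl ether of 25 | C/C=C/[C@@H](c1cc(OC)c(OCc2ccccc2)c(-c2cc([C@H]3c4cc(OCc5ccccc5)c(OC)cc4C[C@@](O)(COCc4ccccc4)[C@@H]3COCc3ccccc3)cc(OC)c2OCc2ccccc2)c1)OCC#C
F7 | step 9 | (1S,2R,3S)-tetralin 3-hydroxy-2,3-dicarboxylic acid, ring B dimethyl acetal | COC(OC)c1cc(OC)c(OCc2ccccc2)c(-c2cc([C@H]3c4cc(OCc5ccccc5)c(OC)cc4C[C@@](O)(C(=O)O)[C@@H]3C(=O)O)cc(OC)c2OCc2ccccc2)c1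
A1 | alternative 1 | ring A pivalate of the target | COc1ccc(C[C@@]2(O)CO[C@H](c3cc(OC)c(O)c(-c4cc([C@H]5c6cc(O)c(OC)cc6C[C@@](O)(CO)[C@@H]5CO)cc(OC)c4O)c3)[C@H]2CO)cc1OC(=O)C(C)(C)C
A2 | alternative 1 | bis-tetrahydrofuran: ring A pivalate unit and a second olivil-type unit with a free 4-hydroxy-3-methoxybenzyl group | COc1ccc(C[C@@]2(O)CO[C@H](c3cc(OC)c(O)c(-c4cc([C@H]5OC[C@](O)(Cc6ccc(O)c(OC)c6)[C@@H]5CO)cc(OC)c4O)c3)[C@H]2CO)cc1OC(=O)C(C)(C)C
A3 | alternative 2 | ethyl 1,2-cis-7-(benzyloxy)-1-hydroxy-6-methoxy-3-methylidene-1,2,3,4-tetrahydronaphthalene-2-carboxylate | CCOC(=O)[C@H]1C(=C)Cc2cc(OC)c(OCc3ccccc3)cc2[C@H]1O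
A4 | alternative 2 | 5-(benzyloxy)-4-methoxy-2-methylbenzaldehyde | O=Cc1cc(OCc2ccccc2)c(OC)cc1C
A5 | alternative 2 | ethyl buta-2,3-dienoate | CCOC(=O)C=C=C
A6 | alternative 3 | olivil-type tetrahydrofuran carrying the formyl biaryl, ring A tosylate | COc1ccc(C[C@@]2(O)CO[C@H](c3cc(OC)c(O)c(-c4cc(C=O)cc(OC)c4O)c3)[C@H]2CO)cc1OS(=O)(=O)c1ccc(C)cc1
A7 | alternative 3 | acyclic dibenzylbutanetriol precursor of A6 | COc1ccc(C[C@@](O)(CO)[C@H](CO)Cc2cc(OC)c(O)c(-c3cc(C=O)cc(OC)c3O)c2)cc1OS(=O)(=O)c1ccc(C)cc1
A8 | alternative 3 | para-quinone methide of A7 | COc1ccc(C[C@@](O)(CO)[C@H](CO)C=C2C=C(OC)C(=O)C(c3cc(C=O)cc(OC)c3O)=C2)cc1OS(=O)(=O)c1ccc(C)cc1
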